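**Plan**
- Enabling feature: in ring A (the benzo ring), C3a sits between two oxygen-bearing carbons, C4–OH and C7a–O1, while C5 and C7 are CH. Ring A is therefore the dehydrogenated form of a 2,5-disubstituted cyclohexane-1,3-dione, in which C4 and C7a are equivalent carbonyl carbons and C3a is a carbon nucleophile.
- Retrosynthetic cuts, in order: four O–benzyl bonds; the C5–C6 unsaturation of ring A; O1–C7a (the C2 hydroxyl exchanging onto a 3-methoxy-enone); C2–H (ketone reduction); C3–C3a (dione alkylation by an α-bromodeoxybenzoin); then the dione ring (Michael–Claisen) and the deoxybenzoin (ketone α-arylation).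
- Forward order of rings: ring A is made first as the saturated 1,3-dione, the furan ring O1–C2–C3–C3a–C7a is closed onto it, ring A is aromatized, and the benzyl groups leave last.
- Stereochemistry: C2 and C3 are both set in step 7 by a catalyst-controlled dynamic kinetic transfer hydrogenation of the configurationally labile α-aryl ketone. The ring closure and all later steps break no bond at either centre.

Key step: step 7

Remark: from 12 to 17 the ring-A carbon carrying the aryl-ethyl chain is a stereocentre of no consequence; it is carried as a mixture of epimers (left undefined in the SMILES) and is erased in step 8. Compounds 11–13 are racemic at the benzylic carbon.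

**Step 1**
Reactants: 1 3-[4-(benzyloxy)phenyl]propanal; 2 1-(triphenyl-λ5-phosphanylidene)propan-2-one
Product: 3 (3E)-6-[4-(benzyloxy)phenyl]hex-3-en-2-one
Conditions: CH2Cl2, 25 °C
Reagents that add atoms: none
Why: Wittig olefination with the acetyl-stabilized ylide should give the (E)-enone selectively from the unhindered aliphatic aldehyde.

**Step 2**
Reactants: 3 (3E)-6-[4-(benzyloxy)phenyl]hex-3-en-2-one; 4 diethyl malonate
Product: 6 5-{2-[4-(benzyloxy)phenyl]ethyl}cyclohexane-1,3-dione, via keto ester 5 (not isolated)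
Conditions: NaOEt, EtOH, reflux; then aq NaOH, reflux; then 2 M HCl, 70 °C
Reagents that add atoms: none
Why: Conjugate addition of sodiomalonate, intramolecular Claisen closure of the methyl ketone enolate onto an ester, saponification and decarboxylation of the β-keto acid should build the 5-substituted cyclohexane-1,3-dione in the classical dimedone manner, the aryl benzyl ether tolerating aqueous base and brief dilute acid.

**Step 3**
Reactants: 7 1-[4-(benzyloxy)phenyl]ethan-1-one; 8 1,3-bis(benzyloxy)-5-bromobenzene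
Product: 9 2-[3,5-bis(benzyloxy)phenyl]-1-[4-(benzyloxy)phenyl]ethan-1-one
Conditions: Pd2(dba)3 (1.5 mol %), Xantphos (3.6 mol %), NaOtBu, THF, 70 °C
Reagents that add atoms: none
Why: Palladium-catalysed α-arylation of the acetophenone enolate (Buchwald–Hartwig type) should join the two rings, mono-arylation being favoured because the more acidic deoxybenzoin product rests as its enolate.

**Step 4**
Reactants: 9 2-[3,5-bis(benzyloxy)phenyl]-1-[4-(benzyloxy)phenyl]ethan-1-one
Product: 11 2-[3,5-bis(benzyloxy)phenyl]-1-[4-(benzyloxy)phenyl]-2-bromoethan-1-one, via silyl enol ether 10 (not isolated)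
Conditions: LiN(SiMe3)2, Me3SiCl, THF, −78 °C; then NBS, −78 °C
Reagents that add atoms: N-bromosuccinimide, O=C1CCC(=O)N1Br
Why: The only possible enolate is trapped as its silyl enol ether, which NBS should brominate at carbon at low temperature faster than it attacks the electron-rich 3,5-dialkoxyphenyl ring, giving the racemic α-bromo ketone.

**Step 5**
Reactants: 6 5-{2-[4-(benzyloxy)phenyl]ethyl}cyclohexane-1,3-dione; 11 2-[3,5-bis(benzyloxy)phenyl]-1-[4-(benzyloxy)phenyl]-2-bromoethan-1-one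
Product: 12 2-{1-[3,5-bis(benzyloxy)phenyl]-2-[4-(benzyloxy)phenyl]-2-oxoethyl}-5-{2-[4-(benzyloxy)phenyl]ethyl}cyclohexane-1,3-dione
Conditions: K2CO3, CHCl3, 25 °C
Reagents that add atoms: none
Why: The soft potassium enolate of the cyclic 1,3-dione should displace the doubly activated (benzylic, α-keto) bromide by SN2 C-alkylation, as in the phenacylation of cyclohexane-1,3-diones, forming the C3–C3a bond with a racemic, labile benzylic centre.

**Step 6**
Reactants: 12 2-{1-[3,5-bis(benzyloxy)phenyl]-2-[4-(benzyloxy)phenyl]-2-oxoethyl}-5-{2-[4-(benzyloxy)phenyl]ethyl}cyclohexane-1,3-dione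
Product: 13 2-{1-[3,5-bis(benzyloxy)phenyl]-2-[4-(benzyloxy)phenyl]-2-oxoethyl}-5-{2-[4-(benzyloxy)phenyl]ethyl}-3-methoxycyclohex-2-en-1-one
Conditions: Me3SiCHN2, MeOH/toluene, 0 °C
Reagents that add atoms: (trimethylsilyl)diazomethane, C[Si](C)(C)C=[N+]=[N-]
Why: O-Methylation of the vinylogous acid should block Paal–Knorr-type furan formation through the dione oxygen and turn C7a into a vinylogous ester carbon carrying a leaving group, either oxygen giving the same constitution.

**Step 7**
Reactants: 13 2-{1-[3,5-bis(benzyloxy)phenyl]-2-[4-(benzyloxy)phenyl]-2-oxoethyl}-5-{2-[4-(benzyloxy)phenyl]ethyl}-3-methoxycyclohex-2-en-1-one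
Product: 15 (2S,3S)-3-[3,5-bis(benzyloxy)phenyl]-2-[4-(benzyloxy)phenyl]-6-{2-[4-(benzyloxy)phenyl]ethyl}-3,5,6,7-tetrahydro-1-benzofuran-4(2H)-one, via hydroxy enol ether 14 (not isolated)
Conditions: RuCl[(S,S)-TsDPEN](p-cymene) (2 mol %), HCO2H/Et3N (5:2), DMF, 40 °C; then PPTS (20 mol %), toluene, 4 Å sieves, 60 °C
Reagents that add atoms: none
Why: Et3N/HCO2H should keep the C–H next to the aryl ketone of 13 (benzylic, allylic and α to C=O) epimerizing, so the Noyori–Ikariya transfer hydrogenation runs as a dynamic kinetic resolution in which the (S,S)-ligand sets the carbinol carbon (C2 of the target) as S through the usual aryl/arene CH–π contact, and hydride enters anti to the bulky 2,6-disubstituted cyclohexenyl group of the faster-reacting ketone enantiomer (Felkin–Anh), fixing C3 as S in alcohol 14. Mild acid then protonates the vinylogous ester at the C4 carbonyl, the C2 hydroxyl adds to the resulting oxocarbenium carbon C7a in a 5-exo-trig closure, and loss of methanol restores the conjugated 3-alkoxy-enone, so the O1–C7a bond and the furan ring O1–C2–C3–C3a–C7a arise by addition–elimination with no bond to C2 or C3 broken. The closest known reaction types are the dynamic transfer hydrogenation of α-aryl aryl ketones such as isoflavanones and the acid-catalysed alcohol exchange of 3-alkoxycyclohex-2-enones. The step needs chemoselectivity (aryl ketone reduced, vinylogous ester untouched by the ruthenium hydride), which the low electrophilicity of the 3-alkoxy-enone secures, and retention at C2, which the mild acid secures by avoiding benzylic ionization. No regiochemical choice arises in the closure, because C7a is the only electrophilic carbon within five-ring reach and the two oxygen-bearing carbons of ring A were equivalent before O-methylation.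

**Step 8**
Reactants: 15 (2S,3S)-3-[3,5-bis(benzyloxy)phenyl]-2-[4-(benzyloxy)phenyl]-6-{2-[4-(benzyloxy)phenyl]ethyl}-3,5,6,7-tetrahydro-1-benzofuran-4(2H)-one
Product: 18 (2S,3S)-3-[3,5-bis(benzyloxy)phenyl]-2-[4-(benzyloxy)phenyl]-6-{2-[4-(benzyloxy)phenyl]ethyl}-2,3-dihydro-1-benzofuran-4-ol, via silyl dienol ether 16 (not isolated), via cyclohexadienone 17 (not isolated)
Conditions: LiN(SiMe3)2, Me3SiCl, THF, −78 °C; then Pd(OAc)2 (1.1 equiv), MeCN, 25 °C
Reagents that add atoms: none
Why: Kinetic α′-enolization and silylation followed by Saegusa–Ito oxidation should introduce the C5–C6 double bond, and the cross-conjugated dienone with a CH2 at C7 tautomerizes at once to the phenol, so ring A becomes aromatic, the C6 epimers converge and the non-acidic C2 and C3 stay untouched.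

**Step 9**
Reactants: 18 (2S,3S)-3-[3,5-bis(benzyloxy)phenyl]-2-[4-(benzyloxy)phenyl]-6-{2-[4-(benzyloxy)phenyl]ethyl}-2,3-dihydro-1-benzofuran-4-ol
Product: 19 5-[(2S,3S)-4-hydroxy-2-(4-hydroxyphenyl)-6-[2-(4-hydroxyphenyl)ethyl]-2,3-dihydro-1-benzofuran-3-yl]benzene-1,3-diol
Conditions: H2 (1 atm), 10% Pd/C, EtOAc/MeOH, 25 °C
Reagents that add atoms: none
Why: Hydrogenolysis over palladium should cleave the four primary benzyl aryl ethers much faster than the ring benzylic C2–O1 bond of the 2-aryl-2,3-dihydrobenzofuran under neutral conditions, releasing the pentaphenol without touching the stereocentres.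

**Compound list**
1 | 3-[4-(benzyloxy)phenyl]propanal | O=CCCc1ccc(OCc2ccccc2)cc1 | starting material
2 | 1-(triphenyl-λ5-phosphanylidene)propan-2-one | CC(=O)C=P(c1ccccc1)(c1ccccc1)c1ccccc1 | starting material
3 | (3E)-6-[4-(benzyloxy)phenyl]hex-3-en-2-one | CC(=O)/C=C/CCc1ccc(OCc2ccccc2)cc1 | intermediate
4 | diethyl malonate | CCOC(=O)CC(=O)OCC | starting material
5 | ethyl 2-{2-[4-(benzyloxy)phenyl]ethyl}-4,6-dioxocyclohexane-1-carboxylate (as sodium enolate, not isolated) | CCOC(=O)C1C(CCc2ccc(OCc3ccccc3)cc2)CC(=O)CC1=O | intermediate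
6 | 5-{2-[4-(benzyloxy)phenyl]ethyl}cyclohexane-1,3-dione | O=C1CC(=O)CC(CCc2ccc(OCc3ccccc3)cc2)C1 | intermediate
7 | 1-[4-(benzyloxy)phenyl]ethan-1-one | CC(=O)c1ccc(OCc2ccccc2)cc1 | starting material
8 | 1,3-bis(benzyloxy)-5-bromobenzene | Brc1cc(OCc2ccccc2)cc(OCc2ccccc2)c1 | starting material
9 | 2-[3,5-bis(benzyloxy)phenyl]-1-[4-(benzyloxy)phenyl]ethan-1-one | O=C(Cc1cc(OCc2ccccc2)cc(OCc2ccccc2)c1)c1ccc(OCc2ccccc2)cc1 | intermediate
10 | {[(Z)-2-[3,5-bis(benzyloxy)phenyl]-1-[4-(benzyloxy)phenyl]ethenyl]oxy}trimethylsilane (not isolated) | C[Si](C)(C)O/C(c1ccc(OCc2ccccc2)cc1)=C\c1cc(OCc2ccccc2)cc(OCc2ccccc2)c1 | intermediate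
11 | 2-[3,5-bis(benzyloxy)phenyl]-1-[4-(benzyloxy)phenyl]-2-bromoethan-1-one (racemic) | O=C(C(Br)c1cc(OCc2ccccc2)cc(OCc2ccccc2)c1)c1ccc(OCc2ccccc2)cc1 | intermediate
12 | 2-{1-[3,5-bis(benzyloxy)phenyl]-2-[4-(benzyloxy)phenyl]-2-oxoethyl}-5-{2-[4-(benzyloxy)phenyl]ethyl}cyclohexane-1,3-dione (enolized; stereoisomer mixture) | O=C(C(c1cc(OCc2ccccc2)cc(OCc2ccccc2)c1)C1C(=O)CC(CCc2ccc(OCc3ccccc3)cc2)CC1=O)c1ccc(OCc2ccccc2)cc1 | intermediate
13 | 2-{1-[3,5-bis(benzyloxy)phenyl]-2-[4-(benzyloxy)phenyl]-2-oxoethyl}-5-{2-[4-(benzyloxy)phenyl]ethyl}-3-methoxycyclohex-2-en-1-one (stereoisomer mixture) | COC1=C(C(C(=O)c2ccc(OCc3ccccc3)cc2)c2cc(OCc3ccccc3)cc(OCc3ccccc3)c2)C(=O)CC(CCc2ccc(OCc3ccccc3)cc2)C1 | intermediate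
14 | 2-{(1S,2S)-1-[3,5-bis(benzyloxy)phenyl]-2-[4-(benzyloxy)phenyl]-2-hydroxyethyl}-5-{2-[4-(benzyloxy)phenyl]ethyl}-3-methoxycyclohex-2-en-1-one (ring epimers; not isolated) | COC1=C([C@@H]([C@H](O)c2ccc(OCc3ccccc3)cc2)c2cc(OCc3ccccc3)cc(OCc3ccccc3)c2)C(=O)CC(CCc2ccc(OCc3ccccc3)cc2)C1 | intermediate
15 | (2S,3S)-3-[3,5-bis(benzyloxy)phenyl]-2-[4-(benzyloxy)phenyl]-6-{2-[4-(benzyloxy)phenyl]ethyl}-3,5,6,7-tetrahydro-1-benzofuran-4(2H)-one (C6 epimers) | O=C1C2=C(CC(CCc3ccc(OCc4ccccc4)cc3)C1)O[C@H](c1ccc(OCc3ccccc3)cc1)[C@H]2c1cc(OCc2ccccc2)cc(OCc2ccccc2)c1 | intermediate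
16 | {[(2S,3S)-3-[3,5-bis(benzyloxy)phenyl]-2-[4-(benzyloxy)phenyl]-6-{2-[4-(benzyloxy)phenyl]ethyl}-2,3,6,7-tetrahydro-1-benzofuran-4-yl]oxy}trimethylsilane (C6 epimers; not isolated) | C[Si](C)(C)OC1=CC(CCc3ccc(OCc4ccccc4)cc3)CC(O[C@H](c3ccc(OCc4ccccc4)cc3)[C@H]2c3cc(OCc4ccccc4)cc(OCc4ccccc4)c3)=C12 | intermediate
17 | (2S,3S)-3-[3,5-bis(benzyloxy)phenyl]-2-[4-(benzyloxy)phenyl]-6-{2-[4-(benzyloxy)phenyl]ethyl}-3,7-dihydro-1-benzofuran-4(2H)-one (not isolated) | O=C1C2=C(CC(CCc3ccc(OCc4ccccc4)cc3)=C1)O[C@H](c1ccc(OCc3ccccc3)cc1)[C@H]2c1cc(OCc2ccccc2)cc(OCc2ccccc2)c1 | intermediate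
18 | (2S,3S)-3-[3,5-bis(benzyloxy)phenyl]-2-[4-(benzyloxy)phenyl]-6-{2-[4-(benzyloxy)phenyl]ethyl}-2,3-dihydro-1-benzofuran-4-ol | c1ccccc1COc1ccc(CCc2cc(O)c3c(c2)O[C@H](c2ccc(OCc4ccccc4)cc2)[C@H]3c2cc(OCc4ccccc4)cc(OCc4ccccc4)c2)cc1 | intermediate
19 | 5-[(2S,3S)-4-hydroxy-2-(4-hydroxyphenyl)-6-[2-(4-hydroxyphenyl)ethyl]-2,3-dihydro-1-benzofuran-3-yl]benzene-1,3-diol | Oc1ccc(CCc2cc(O)c3c(c2)O[C@H](c2ccc(O)cc2)[C@H]3c2cc(O)cc(O)c2)cc1 | target

**Totals and risks**
Total step count: 9. Longest linear sequence: 7 steps (1, 2, 5, 6, 7, 8, 9; the branch 3, 4, 5–9 is equally long).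

The three steps most likely to fail:

Step 7. Epimerization at the benzylic carbon of 13 may be too slow, or hydride delivery may not discriminate between the two bulky α-substituents, so the diastereomeric alcohol forms and closes to the cis isomer. Acid could then carry that cis isomer through C2 ionization into the enantiomeric trans series, and the ketone enol may also lose methanol to an aromatic furan. The fallback gives up the dynamic resolution and sets out from 13. Substrate-controlled reduction (NaBH4, CeCl3·7H2O, MeOH/THF, −40 °C) should give the racemic Felkin alcohol, that is 14 together with the (1R,2R)-configured alcohol F1. The same PPTS closure through the O1–C7a bond then gives the racemic trans ketone, that is 15 together with the (2R,3R)-configured ketone F2. Preparative chromatography on a chiral stationary phase with supercritical CO2 separates the enantiomers, and the route is rejoined at 15.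

Step 5. The ambident dione enolate may be alkylated at oxygen, and 12 may cyclodehydrate prematurely to the furan on base or on silica. The fallback forms the C3–C3a bond by cross-coupling and sets out from 6 and 9. Compound 6 is converted with MeOH and catalytic TsOH into 5-{2-[4-(benzyloxy)phenyl]ethyl}-3-methoxycyclohex-2-en-1-one F3. This is iodinated at the α-carbon with N-iodosuccinimide in MeCN to 5-{2-[4-(benzyloxy)phenyl]ethyl}-2-iodo-3-methoxycyclohex-2-en-1-one F4. Palladium-catalysed α-alkenylation of the sodium enolate of 9 with F4 (Pd2(dba)3, P(t-Bu)3, NaOtBu, toluene, 60 °C) then gives 13 directly, bypassing 11, 12 and step 6.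

Step 8. β-Hydride elimination may stall at the substituted C6, or the electron-rich phenol product may be oxidized further by Pd(OAc)2. The fallback uses selenium in place of palladium and sets out from 15. LiN(iPr)2 and PhSeCl in THF at −78 °C give (2S,3S)-3-[3,5-bis(benzyloxy)phenyl]-2-[4-(benzyloxy)phenyl]-6-{2-[4-(benzyloxy)phenyl]ethyl}-5-(phenylselanyl)-3,5,6,7-tetrahydro-1-benzofuran-4(2H)-one F5. Oxidation with H2O2 and pyridine in CH2Cl2 at 0 °C and selenoxide syn-elimination give dienone 17, which tautomerizes, and the route is rejoined at 18.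

**Further compounds**
F1 | step 7 | 2-{(1R,2R)-1-[3,5-bis(benzyloxy)phenyl]-2-[4-(benzyloxy)phenyl]-2-hydroxyethyl}-5-{2-[4-(benzyloxy)phenyl]ethyl}-3-methoxycyclohex-2-en-1-one | COC1=C([C@H]([C@@H](O)c2ccc(OCc3ccccc3)cc2)c2cc(OCc3ccccc3)cc(OCc3ccccc3)c2)C(=O)CC(CCc2ccc(OCc3ccccc3)cc2)C1
F2 | step 7 | (2R,3R)-3-[3,5-bis(benzyloxy)phenyl]-2-[4-(benzyloxy)phenyl]-6-{2-[4-(benzyloxy)phenyl]ethyl}-3,5,6,7-tetrahydro-1-benzofuran-4(2H)-one | O=C1C2=C(CC(CCc3ccc(OCc4ccccc4)cc3)C1)O[C@@H](c1ccc(OCc3ccccc3)cc1)[C@@H]2c1cc(OCc2ccccc2)cc(OCc2ccccc2)c1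
F3 | step 5 | 5-{2-[4-(benzyloxy)phenyl]ethyl}-3-methoxycyclohex-2-en-1-one | COC1=CC(=O)CC(CCc2ccc(OCc3ccccc3)cc2)C1
F4 | step 5 | 5-{2-[4-(benzyloxy)phenyl]ethyl}-2-iodo-3-methoxycyclohex-2-en-1-one | COC1=C(C(=O)CC(CCc2ccc(OCc3ccccc3)cc2)C1)I
F5 | step 8 | (2S,3S)-3-[3,5-bis(benzyloxy)phenyl]-2-[4-(benzyloxy)phenyl]-6-{2-[4-(benzyloxy)phenyl]ethyl}-5-(phenylselanyl)-3,5,6,7-tetrahydro-1-benzofuran-4(2H)-one | O=C1C2=C(CC(CCc3ccc(OCc4ccccc4)cc3)C1[Se]c1ccccc1)O[C@H](c1ccc(OCc3ccccc3)cc1)[C@H]2c1cc(OCc2ccccc2)cc(OCc2ccccc2)c1
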